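**Strategy.** The route rests on disconnecting the C6–C7 bond of the chromenedione carbocycle (ring atoms C4a, C5, C6, C7, C8, C8a), where C6 is the gem-dimethyl carbon between the conjugated C5 ketone and the central C7 ketone. The precursor is a monocyclic dihydropyran (O1, C2–C4, C4a, C8a) with an isobutyryl group on C4a and a CMe2CO2Me arm on C8a. Because C8 is quaternary, the isopropyl methine is its only enolisable position. One Dieckmann-type Claisen closure then builds the tetramethylcyclohexenedione ring and its second quaternary centre. A thioester placeholder fixes the enol-ether regiochemistry; C3 and C4 come from one organocatalytic Michael step, C2 from equilibration.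

Key step: step 5

Assumption: syncarpic acid 11 and half ester 1 are catalogue chemicals, and the (2R) configuration is taken to be the thermodynamically preferred one at C2; locants C2–C8a in the text are the chromene locants of the target (pyran C5 and C6 of 7–9 are C4a and C8a).

**Step 1**
Reactants: 1 3-methoxy-2,2-dimethyl-3-oxopropanoic acid; 2 S-ethyl ethanethioate
Product: 4 methyl 5-(ethylsulfanyl)-2,2-dimethyl-3,5-dioxopentanoate, via acid chloride 3 (not isolated)
Conditions: (COCl)2, cat. DMF, CH2Cl2, 0 °C → rt, evaporate; then 2 (2.1 equiv), LiN(SiMe3)2 (2.1 equiv), THF, −78 °C, add 3; aq. NH4Cl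
Reagents that add atoms: oxalyl chloride, O=C(Cl)C(=O)Cl (supplies only the chlorine of intermediate 3)
Why: Crossed Claisen condensation in which the lithium enolate of thioester 2 is C-acylated by acid chloride 3, which has no α-hydrogen and cannot form a ketene, while the second equivalent of enolate takes up the acidic proton of the β-keto thioester and prevents double acylation.

**Step 2**
Reactants: 4 methyl 5-(ethylsulfanyl)-2,2-dimethyl-3,5-dioxopentanoate; 5 3-methylbutanal
Product: 6 methyl 4-[(ethylsulfanyl)carbonyl]-2,2,7-trimethyl-3-oxooct-4-enoate (E/Z mixture)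
Conditions: piperidine (10 mol%), AcOH (10 mol%), 4 Å molecular sieves, CH2Cl2, 0 °C → rt
Reagents that add atoms: none
Why: Knoevenagel condensation of the active methylene of 4 with the aliphatic aldehyde under buffered amine catalysis, the geometric mixture being acceptable because both acyl groups activate the double bond for the next step.

**Step 3**
Reactants: 6 methyl 4-[(ethylsulfanyl)carbonyl]-2,2,7-trimethyl-3-oxooct-4-enoate; 5 3-methylbutanal (3 equiv)
Product: 8 methyl 2-[(3S,4S)-5-[(ethylsulfanyl)carbonyl]-2-methoxy-4-(2-methylpropyl)-3-(propan-2-yl)-3,4-dihydro-2H-pyran-6-yl]-2-methylpropanoate (both C2 anomers), via lactol 7 (not isolated)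
Conditions: (R)-α,α-diphenylprolinol trimethylsilyl ether (15 mol%), PhCO2H (15 mol%), toluene, 0 °C → rt; then MeOH (5 equiv), camphorsulfonic acid (40 mol%), 4 Å molecular sieves, 40 °C
Reagents that add atoms: methanol, CO
Why: Enamine-catalysed Michael addition followed by hemiacetalisation (a formal inverse-electron-demand oxa-Diels–Alder reaction) and acid-catalysed acetalisation; the diphenyl(silyloxy)methyl group of the (R)-catalyst shields one face of the E-enamine and sets C3, the synclinal approach of the acceptor should give the syn adduct, which is the 3,4-trans ring with (3S,4S), and only the ketone oxygen can become the ring oxygen because the thioester does not enolise toward oxygen.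

**Step 4**
Reactants: 8 methyl 2-[(3S,4S)-5-[(ethylsulfanyl)carbonyl]-2-methoxy-4-(2-methylpropyl)-3-(propan-2-yl)-3,4-dihydro-2H-pyran-6-yl]-2-methylpropanoate
Product: 9 methyl 2-[(3S,4S)-2-methoxy-5-(2-methylpropanoyl)-4-(2-methylpropyl)-3-(propan-2-yl)-3,4-dihydro-2H-pyran-6-yl]-2-methylpropanoate
Conditions: iPrZnBr (3 equiv, THF solution), PdCl2(PPh3)2 (10 mol%), toluene, rt; neutral work-up
Reagents that add atoms: isopropylzinc bromide, CC(C)[Zn]Br
Why: Fukuyama coupling, in which zerovalent palladium inserts into the acyl–sulfur bond and transmetalation with the alkylzinc and reductive elimination give the isopropyl ketone, while the methyl ester, the acetal and the enol ether should be untouched.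

**Step 5**
Reactants: 9 methyl 2-[(3S,4S)-2-methoxy-5-(2-methylpropanoyl)-4-(2-methylpropyl)-3-(propan-2-yl)-3,4-dihydro-2H-pyran-6-yl]-2-methylpropanoate
Product: 10 (3S,4S)-2-methoxy-6,6,8,8-tetramethyl-4-(2-methylpropyl)-3-(propan-2-yl)-3,4-dihydro-2H-chromene-5,7(6H,8H)-dione
Conditions: LiN(iPr)2 (1.3 equiv), THF, −78 → −20 °C; aq. NH4Cl at −40 °C
Reagents that add atoms: none
Why: LiN(iPr)2 removes the isopropyl methine proton of the C5 ketone, the only enolisable C–H of 9 (C8 is quaternary and C4–H is cross-conjugated), and the tetrasubstituted lithium enolate attacks the neighbouring C7 ester carbonyl, whose tetrahedral intermediate expels methoxide and leaves the C6–C7 bond. The closest known reaction type is the Dieckmann (intramolecular Claisen) condensation of a ketone enolate with an ester to give a cyclic 2,2-disubstituted 1,3-diketone. The carbocycle (C4a, C5, C6, C7, C8, C8a) closes in the 6-(enolendo)-exo-trig mode, helped by the cis placement of the two arms on the C4a=C8a double bond and by the gem-dimethyl effect. No stereocentre is created, C3 and C4 carry no acidic hydrogen, and the C2 acetal is inert to the base. The step needs C- over O-acylation and must not revert: O-acylation would give a strained enol lactone that methoxide re-opens, whereas the C-acylated product should resist retro-Claisen cleavage because C7 lies between two quaternary carbons and lithium methoxide is aggregated at low temperature.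

**Step 6**
Reactants: 10 (3S,4S)-2-methoxy-6,6,8,8-tetramethyl-4-(2-methylpropyl)-3-(propan-2-yl)-3,4-dihydro-2H-chromene-5,7(6H,8H)-dione; 11 syncarpic acid (1.5 equiv)
Product: 12 ericifolione
Conditions: TsOH·H2O (20 mol%), MeCN, 50 °C
Reagents that add atoms: none
Why: Acid ionises the mixed acetal, the enol of 11 attacks C2 in a Knoevenagel-type condensation with loss of methanol, and the tethered enol oxygen closes the pyran again by a reversible 6-exo-trig oxa-Michael addition, so C2 should settle under thermodynamic control with the syncarpyl group equatorial on the half-chair whose C3 isopropyl and C4 isobutyl groups are trans-diaxial, that is cis to the C3 isopropyl group, (2R).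

**Compound list**
1 | 3-methoxy-2,2-dimethyl-3-oxopropanoic acid (monomethyl dimethylmalonate) | COC(=O)C(C)(C)C(=O)O | starting material
2 | S-ethyl ethanethioate | CCSC(C)=O | starting material
3 | methyl 3-chloro-2,2-dimethyl-3-oxopropanoate (not isolated) | COC(=O)C(C)(C)C(=O)Cl | intermediate
4 | methyl 5-(ethylsulfanyl)-2,2-dimethyl-3,5-dioxopentanoate | CCSC(=O)CC(=O)C(C)(C)C(=O)OC | intermediate
5 | 3-methylbutanal | CC(C)CC=O | starting material
6 | methyl 4-[(ethylsulfanyl)carbonyl]-2,2,7-trimethyl-3-oxooct-4-enoate (E/Z mixture) | CCSC(=O)C(=CCC(C)C)C(=O)C(C)(C)C(=O)OC | intermediate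
7 | methyl 2-[(3S,4S)-5-[(ethylsulfanyl)carbonyl]-2-hydroxy-4-(2-methylpropyl)-3-(propan-2-yl)-3,4-dihydro-2H-pyran-6-yl]-2-methylpropanoate (lactol, both C2 epimers, not isolated) | CC(C)C[C@@H]1C(C(=O)SCC)=C(OC(O)[C@H]1C(C)C)C(C)(C)C(=O)OC | intermediate
8 | methyl 2-[(3S,4S)-5-[(ethylsulfanyl)carbonyl]-2-methoxy-4-(2-methylpropyl)-3-(propan-2-yl)-3,4-dihydro-2H-pyran-6-yl]-2-methylpropanoate (both C2 anomers) | CC(C)C[C@@H]1C(C(=O)SCC)=C(OC(OC)[C@H]1C(C)C)C(C)(C)C(=O)OC | intermediate
9 | methyl 2-[(3S,4S)-2-methoxy-5-(2-methylpropanoyl)-4-(2-methylpropyl)-3-(propan-2-yl)-3,4-dihydro-2H-pyran-6-yl]-2-methylpropanoate (both C2 anomers) | CC(C)C[C@@H]1C(C(=O)C(C)C)=C(OC(OC)[C@H]1C(C)C)C(C)(C)C(=O)OC | intermediate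
10 | (3S,4S)-2-methoxy-6,6,8,8-tetramethyl-4-(2-methylpropyl)-3-(propan-2-yl)-3,4-dihydro-2H-chromene-5,7(6H,8H)-dione (both C2 anomers) | CC(C)C[C@@H]1C2=C(OC(OC)[C@H]1C(C)C)C(C)(C)C(=O)C(C)(C)C2=O | intermediate
11 | syncarpic acid, 5-hydroxy-2,2,6,6-tetramethylcyclohex-4-ene-1,3-dione (enol of 2,2,4,4-tetramethylcyclohexane-1,3,5-trione) | CC1(C)C(=O)C=C(O)C(C)(C)C1=O | starting material
12 | ericifolione, (2R,3S,4S)-2-(2-hydroxy-3,3,5,5-tetramethyl-4,6-dioxocyclohex-1-en-1-yl)-6,6,8,8-tetramethyl-4-(2-methylpropyl)-3-(propan-2-yl)-3,4-dihydro-2H-chromene-5,7(6H,8H)-dione | CC(C)C[C@@H]1C2=C(O[C@@H](C3=C(O)C(C)(C)C(=O)C(C)(C)C3=O)[C@H]1C(C)C)C(C)(C)C(=O)C(C)(C)C2=O | target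

**Step count.** Total: 6 steps. Longest linear sequence: 6 steps (1 → 4 → 6 → 8 → 9 → 10 → 12).

**Steps most likely to fail**

Step 5 (key step). The hindered tetrasubstituted enolate may fail to add to the neopentyl-type ester, or the closure may revert by methoxide-induced retro-Claisen cleavage on warming. The fallback sets out from 9 and replaces the ester by an acyl donor whose leaving group cannot re-open the diketone. SN2 demethylation (LiI, pyridine, reflux) should give 2-[(3S,4S)-2-methoxy-5-(2-methylpropanoyl)-4-(2-methylpropyl)-3-(propan-2-yl)-3,4-dihydro-2H-pyran-6-yl]-2-methylpropanoic acid F1. 1,1'-Carbonyldiimidazole in THF should convert it into 1-{2-[(3S,4S)-2-methoxy-5-(2-methylpropanoyl)-4-(2-methylpropyl)-3-(propan-2-yl)-3,4-dihydro-2H-pyran-6-yl]-2-methylpropanoyl}-1H-imidazole F2. LiN(SiMe3)2 at −78 °C is then expected to close the same C6–C7 bond irreversibly, and the route is rejoined at 10.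

Step 3. The enamine may add slowly or with poor facial selectivity to the hindered, geometrically mixed acceptor, and the hindered ketone may close incompletely to the cyclic enol ether. The fallback sets out from 4 and reverses the roles of donor and acceptor under iminium catalysis. Compound 4 would be added to commercial (E)-5-methyl-2-(propan-2-yl)hex-2-enal F3 with a cinchona-derived primary amine (9-amino-9-deoxy-epi-quinine or its quinidine-derived pseudoenantiomer, whichever delivers 4S) and trifluoroacetic acid. Conjugate addition sets C4, and C3 should settle trans to it by equilibration of the aldehyde α-position. This gives lactol 7, which is acetalised as in step 3 and returns to the route at 8.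

Step 4. Oxidative addition into the electron-rich vinylogous thiocarbonate may be slow, β-hydride elimination from the isopropylpalladium intermediate may cause isomerisation or reduction, and the zinc Lewis acid may open the mixed acetal with loss of enol-ether regiochemistry. The fallback sets out from 8 and builds the ketone in three operations. Fukuyama reduction (Et3SiH, palladium on carbon, acetone) should give methyl 2-[(3S,4S)-5-formyl-2-methoxy-4-(2-methylpropyl)-3-(propan-2-yl)-3,4-dihydro-2H-pyran-6-yl]-2-methylpropanoate F4. Addition of iPrMgCl·LiCl at −78 °C should give methyl 2-[(3S,4S)-5-(1-hydroxy-2-methylpropyl)-2-methoxy-4-(2-methylpropyl)-3-(propan-2-yl)-3,4-dihydro-2H-pyran-6-yl]-2-methylpropanoate F5 as a carbinol mixture. Dess–Martin periodinane buffered with NaHCO3 then returns to the route at 9.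

**Further compounds**
F1 | step 5 | 2-[(3S,4S)-2-methoxy-5-(2-methylpropanoyl)-4-(2-methylpropyl)-3-(propan-2-yl)-3,4-dihydro-2H-pyran-6-yl]-2-methylpropanoic acid | CC(C)C[C@@H]1C(C(=O)C(C)C)=C(OC(OC)[C@H]1C(C)C)C(C)(C)C(=O)O
F2 | step 5 | 1-{2-[(3S,4S)-2-methoxy-5-(2-methylpropanoyl)-4-(2-methylpropyl)-3-(propan-2-yl)-3,4-dihydro-2H-pyran-6-yl]-2-methylpropanoyl}-1H-imidazole | CC(C)C[C@@H]1C(C(=O)C(C)C)=C(OC(OC)[C@H]1C(C)C)C(C)(C)C(=O)n1ccnc1
F3 | step 3 | (E)-5-methyl-2-(propan-2-yl)hex-2-enal (purchased) | CC(C)C/C=C(C=O)\C(C)C
F4 | step 4 | methyl 2-[(3S,4S)-5-formyl-2-methoxy-4-(2-methylpropyl)-3-(propan-2-yl)-3,4-dihydro-2H-pyran-6-yl]-2-methylpropanoate | CC(C)C[C@@H]1C(C=O)=C(OC(OC)[C@H]1C(C)C)C(C)(C)C(=O)OC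
F5 | step 4 | methyl 2-[(3S,4S)-5-(1-hydroxy-2-methylpropyl)-2-methoxy-4-(2-methylpropyl)-3-(propan-2-yl)-3,4-dihydro-2H-pyran-6-yl]-2-methylpropanoate | CC(C)C[C@@H]1C(C(O)C(C)C)=C(OC(OC)[C@H]1C(C)C)C(C)(C)C(=O)OC
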